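Readings and results are simulated with made-up constants.

The easy thing to read in these runs is what is left, so I work with the fraction of the starting material charge still there. The question is whether the next flask needs its partner charge changed before material is spent on it.

| flask | starting material | partner | capture agent | remark | time |
|---|---|---|---|---|---|
| alpha | 0.40 M | 0.76 M | 0.080 M | run made earlier |  |
| epsilon | 1.6 M | 0.76 M | 0.080 M | run made earlier |  |
| theta | 0.80 M | 0.38 M | 0.080 M | run made earlier |  |
| flask | 0.80 M | 0.760 M | 0.0800 M |  | 5.0 h |

| run | time / h | starting material / % | single product / % |
|---|---|---|---|
| alpha | 0.833 | 25 | 34 |
| alpha | 1.50 | 16 | 34 |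
| alpha | 2.50 | 14 | 26 |
| alpha | 3.00 | 8 | 24 |
| epsilon | 0.250 | 71 | 27 |
| epsilon | 0.500 | 64 | 27 |
| epsilon | 1.33 | 60 | 29 |
| epsilon | 3.00 | 57 | 28 |
| theta | 0.417 | 71 | 23 |
| theta | 1.00 | 63 | 27 |
| theta | 2.00 | 59 | 27 |
| theta | 3.00 | 60 | 28 |

(readings scatter by 2 percentage points)

1. amount of starting material at 5.0 h, in percent of the starting material charged
2. amount of single product at 5.0 h, in percent of the starting material charged
3. amount of double product at 5.0 h, in percent of the starting material charged
4. amount of tris adduct at 5.0 h, in percent of the starting material charged



Suppose single product takes up partner with the same rate constant as starting material does, a selectivity factor of about one, and no other path counts. Then partner and clock cancel, and the fraction of single product equals the fraction left times the logarithm of its inverse. This curve tops at a fraction left of 36.8%, where it equals that same fraction. I divide the single product read by the curve at alpha's first reading and at the last readings of epsilon and theta. The mean of these quotients is 0.923, and this is my curve factor, a value read from these few readings with their scatter in it.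

Next I ask how far the flask goes. Charged partner per starting material gone is 1.19 in theta, whose last readings stand at 59% and 60% left, and 2.07 in alpha at its last reading. The flask charges 0.950 of partner per starting material. If the flask takes up its partner charge by the time asked and its ratio lies between those two, the fraction left lies between 20.0% and 54.0%. The curve times the factor then gives 29.7% and 30.7% of single product at those ends, and 33.9% at the top between them. So I commit to single product in that range, and I leave the partner charge as it is.

The forecast gives 33% starting material, 31% single product, 30% double product and 6% tris adduct, reasoning that “partner is essentially exhausted by 5 h”.

The flask gives 31.2% starting material, 33.9% single product, 15.2% double product and 5.50% tris adduct.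

    starting material + partner → single product (k = 0.0520 M⁻¹ min⁻¹)
    partner + single product → double product (k = 0.0490 M⁻¹ min⁻¹)
    partner + double product → tris adduct (k = 0.0340 M⁻¹ min⁻¹)
    starting material + double product → side product (k = 0.00380 M⁻¹ min⁻¹)
    single product + capture agent → trapped intermediate (k = 0.00630 M⁻¹ min⁻¹)

At 5.0 h the flask holds 0% of its partner charge, less than the 31% of its starting material. The curve times the curve factor, at the flask's fraction left, gives 33.5% of single product, against the 33.9% found. In the flask charged with 0.32 M of starting material, 3.79% is left, so the curve times the curve factor gives 11.5%, and that flask holds 12.9% of single product.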